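Remark on the chemistry: the SMILES is read as (2S)-7,4'-dihydroxy-6,8,3'-triprenylflavanone; 7-hydroxychromone, 4-bromophenol and 2-methylbut-3-en-2-ol are taken as catalogue compounds.

## The problem

The target 16 is a flavanone. Ring A (C4a, C5, C6, C7, C8, C8a) is fused to the pyranone ring C (O1, C2, C3, C4=O), and ring B (a 4-hydroxyphenyl group) sits on C2. There are free hydroxyls on C7 and C4' and prenyl groups on C6, C8 and C3'.

C2 is the only stereocentre, so nothing in the molecule can control it and its (S) configuration must come from a chiral catalyst or reagent. C2 is also labile: base opens ring C by E1cB cleavage of the O1–C2 bond to a 2'-hydroxychalcone, which recloses as the racemate. Every operation after C2 is set must therefore be free of strong base.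

All three prenyl groups sit ortho to a phenol oxygen, and ring A carries four contiguous substituents (O1, prenyl, OH, prenyl). Direct C-prenylation of phenols is unselective (O against C, mono against poly, ortho against para). The ortho-prenylphenol units close to 2,2-dimethylchromans under acid, and the trisubstituted olefins rule out hydrogenolysis and strong electrophiles, so benzyl, acid-labile and base-labile protecting groups each collide with something.

Two features of the structure make the plan possible:

- C2 is the β-carbon of the unit O1–C2–C3–C4(=O) of ring C. At the chromone oxidation level (C2=C3) the C2–C1' bond is therefore a conjugate-addition bond to a flat, achiral vinylogous ester.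
- Each prenyl CH2 is bound to a ring carbon ortho to a phenol oxygen (C6 and C8 to O7 in ring A, C3' to O4' in ring B). Each C-prenyl group is thus the [3,3] image of an O-(1,1-dimethylallyl) ether. Because O7 is flanked by prenyl groups on both sides, it does not matter which ortho position is filled first.

## Retrosynthesis

**16 to 13.** The C6–CH2 and C3'–CH2 bonds are cut by a double retro-Claisen step, which leads to the bis(1,1-dimethylallyl) ether 13. The two free phenols of 16 are masked in 13 by the very atoms that become the prenyl groups, so no protecting group is put on or taken off. The last step is a reagent-free isomerisation in a neutral solvent, the gentlest treatment available for C2. On ring A only C6 is open (C8 carries the first prenyl group and the para position C4a is substituted). On ring B the two ortho positions are equivalent. The forward reaction is asked only to run below the temperature at which ring C opens.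

**13 to 7 and 12.** The C2–C1' bond is cut. Going back to the chromone 7 removes the stereocentre, and ring B becomes the arylboronic acid 12. Cutting O1–C2 instead (the chalcone cut) would close the ring by the reverse of the racemisation path, which is reversible and hard to control. The C–C cut gives an irreversible bond formation under catalyst control. The precursors are two achiral fragments of 19 and 11 carbon atoms. The forward reaction must transfer the aryl group to C2 of the enone in the presence of one trisubstituted and two monosubstituted isolated alkenes, without added base.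

**7 to 6, 5 and 4.** The C8 prenyl group of 7 is traced by the same retron to the ether 5 of 7-hydroxychromone 4. Rearrangement gives 6, and a second etherification with carbonate 3 gives 7. If the rearrangement of 5 went to C6 instead of C8, the isomer would converge on 16 in the last step, so the regiochemistry of this step is not critical.

**12 to 9 and 8.** The C–B bond is cut to the aryl bromide 9 (bromine–lithium exchange, borylation). Ether 9 comes from 4-bromophenol 8 and carbonate 3.

**3 to 1.** The carbonate 3, which supplies all three C5 units, is cut at the carbonate C–O bond to 2-methylbut-3-en-2-ol 1 and di-tert-butyl dicarbonate.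

## Roads not taken

**Alternative 1:** the obvious cut is at O1–C2 and C3–C(β) (the chalcone route). A protected diprenyl acetophenone, 1-[2-hydroxy-4-(methoxymethoxy)-3,5-diprenylphenyl]ethanone A1, and the aldehyde 4-(methoxymethoxy)-3-prenylbenzaldehyde A2 would be joined by Claisen–Schmidt condensation. Deprotection would give the chalcone A3, and the forward key step would be its oxa-Michael ring closure.
- The closure is the microscopic reverse of the racemisation path, so without an activating group on the enone it gives essentially the racemate A4.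
- A1 and A2 each need direct phenol C-prenylation, which is unselective, and protecting groups whose acidic removal sits next to three ortho-prenylphenol units.
- The chosen plan sets C2 by an irreversible C–C bond formation and needs no protecting group.

**Alternative 2:** both ring-A bonds C4a–C4 and C8a–O1 are cut, leading to the aryne A5 (3,5-diprenyl-4-(methoxymethoxy)benzyne) and the cinnamic acid A6. In the forward step the carboxylate oxygen adds to the aryne, the aryl anion attacks the acyl carbon, and the resulting 2'-hydroxychalcone closes to the flavanone.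
- The oxygen would have to add to the aryne carbon that is flanked by the prenyl group.
- The steric effect of that prenyl group and the inductive effect of the oxygen two carbons away both send the nucleophile to the other aryne carbon, so the carbonyl would end up beside the prenyl group.
- The product would be racemic, and the precursor of A5 is itself a pentasubstituted benzene.

**Alternative 3:** the three aryl–CH2 bonds are cut last. (S)-7,4'-Dihydroxyflavanone A7 would be made first, iodinated to the 6,8,3'-triiodide A8, and coupled three times with tributyl(prenyl)stannane (Stille coupling).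
- On ring B, C3' and C5' are equally activated, so iodination cannot be stopped cleanly at one position.
- Allylstannanes can couple at either terminus.
- Three hot palladium couplings on a free-phenol flavanone put C2 at risk.
- The sigmatropic route fixes every position by construction and needs no metal in the last step.

Key step: step 7

## Steps

Step 1
Reactants: 1 2-methylbut-3-en-2-ol
Product: 3 tert-butyl 2-methylbut-3-en-2-yl carbonate, via lithium 2-methylbut-3-en-2-olate 2 (not isolated)
Conditions: n-BuLi, THF, −78 to 0 °C; then Boc2O, 0 °C to rt; H2O work-up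
Reagents that add atoms: di-tert-butyl dicarbonate, CC(C)(C)OC(=O)OC(=O)OC(C)(C)C
Why: Acylation of a tertiary lithium alkoxide with Boc2O is the standard route to tertiary allylic tert-butyl carbonates; the alkoxide is needed because the tertiary alcohol is too hindered for direct acylation.

Step 2
Reactants: 4 7-hydroxy-4H-chromen-4-one; 3 tert-butyl 2-methylbut-3-en-2-yl carbonate
Product: 5 7-[(2-methylbut-3-en-2-yl)oxy]-4H-chromen-4-one
Conditions: Pd(PPh3)4 (3 mol%), THF, 4 Å molecular sieves, 0 °C, short reaction time
Reagents that add atoms: none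
Why: Tsuji–Trost decarboxylative O-allylation: zerovalent palladium ionises 3, the tert-butoxide set free deprotonates the phenol, and the phenoxide attacks the more substituted terminus of the 1,1-dimethyl-π-allyl complex to give the branched ether under kinetic control at low temperature.

Step 3
Reactants: 5 7-[(2-methylbut-3-en-2-yl)oxy]-4H-chromen-4-one
Product: 6 7-hydroxy-8-(3-methylbut-2-en-1-yl)-4H-chromen-4-one
Conditions: PhNEt2, 130 °C
Reagents that add atoms: none
Why: Aromatic Claisen rearrangement: the [3,3] shift delivers the terminal CH2 of the 1,1-dimethylallyl group to the ortho carbon and enolisation restores the phenol, turning the ether into a C-prenyl group. C8 is expected to be preferred, as in 7-allyloxy-coumarins and -chromones, where the C7–C8 bond has the higher double-bond character, and the choice is not critical because both ortho positions of O7 are prenylated in the end.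

Step 4
Reactants: 6 7-hydroxy-8-(3-methylbut-2-en-1-yl)-4H-chromen-4-one; 3 tert-butyl 2-methylbut-3-en-2-yl carbonate
Product: 7 7-[(2-methylbut-3-en-2-yl)oxy]-8-(3-methylbut-2-en-1-yl)-4H-chromen-4-one
Conditions: Pd(PPh3)4 (5 mol%), THF, 4 Å molecular sieves, 0 °C
Reagents that add atoms: none
Why: Same Tsuji–Trost O-allylation as in step 2; the new ether is at once the protecting group of O7 for step 7 and the source of the C6 prenyl group in step 8.

Step 5
Reactants: 8 4-bromophenol; 3 tert-butyl 2-methylbut-3-en-2-yl carbonate
Product: 9 1-bromo-4-[(2-methylbut-3-en-2-yl)oxy]benzene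
Conditions: Pd(PPh3)4 (3 mol%), THF, 4 Å molecular sieves, 0 °C
Reagents that add atoms: none
Why: Tsuji–Trost O-allylation as in step 2; at 0 °C ionisation of the allylic carbonate is much faster than oxidative addition of the electron-rich aryl bromide to zerovalent palladium.

Step 6
Reactants: 9 1-bromo-4-[(2-methylbut-3-en-2-yl)oxy]benzene
Product: 12 {4-[(2-methylbut-3-en-2-yl)oxy]phenyl}boronic acid, via aryllithium 10 (not isolated), via lithium aryltriisopropoxyborate 11 (not isolated)
Conditions: n-BuLi, THF, −78 °C; B(OiPr)3, −78 °C to rt; sat. aq. NH4Cl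
Reagents that add atoms: triisopropyl borate, CC(C)OB(OC(C)C)OC(C)C; water, O
Why: Bromine–lithium exchange followed by borylation and hydrolysis is the standard route to arylboronic acids; the tertiary allyl ether has no α-hydrogen for a Wittig rearrangement, and the near-neutral work-up spares it from acid ionisation.

Step 7
Reactants: 7 7-[(2-methylbut-3-en-2-yl)oxy]-8-(3-methylbut-2-en-1-yl)-4H-chromen-4-one; 12 {4-[(2-methylbut-3-en-2-yl)oxy]phenyl}boronic acid
Product: 13 (2S)-7-[(2-methylbut-3-en-2-yl)oxy]-2-{4-[(2-methylbut-3-en-2-yl)oxy]phenyl}-8-(3-methylbut-2-en-1-yl)-2,3-dihydro-4H-chromen-4-one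
Conditions: [Rh(OH)(cod)]2 (2.5 mol%), (S)-MeO-F12-BIPHEP [(S)-6,6'-dimethoxy-2,2'-bis{bis(3,4,5-trifluorophenyl)phosphino}-1,1'-biphenyl] (5.5 mol%), 12 (2–3 equiv), toluene/H2O 10:1, 25–40 °C, no added base
Reagents that add atoms: none
Why: This is a Hayashi–Miyaura asymmetric 1,4-addition, a reaction type shown for arylboronic acids and chromones with electron-poor biaryl bisphosphine complexes of monovalent rhodium. Transmetalation from boron to the hydroxo-rhodium complex gives an aryl–rhodium species, the C2=C3 bond of 7 coordinates, the aryl group migrates to C2 to give an oxa-π-allyl rhodium enolate, and water protonates C3 and regenerates Rh–OH. No ring is closed: ring C is already present in 7 and only C2 and C3 change hybridisation. The new stereocentre C2 is controlled by the ligand alone, whose C2-symmetric pocket leaves one face of the flat C2=C3 bond open to the migrating aryl group. By the sense in which (S)-configured biaryl bisphosphines arylate six-membered cyclic enones (O1 takes the place of the ring CH2 on the β-carbon and the descriptor is unchanged), the (S)-ligand should give (2S); the sense is to be confirmed on the first run and the (R)-ligand used if it is reversed. The step needs aryl transfer to the enone and not to the isolated alkenes; the enone is polarised by C4=O and O1 and binds rhodium as a chelating π-system, whereas the two vinyl groups are unactivated and attached to a quaternary carbon and the prenyl olefin is trisubstituted. Because both phenol oxygens are ethers no phenoxide deactivates the chromone, and because no base is added the E1cB opening of ring C, the path by which C2 would racemise, should not compete. The C–C bond formation is irreversible, so the configuration is fixed under kinetic control.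

Step 8
Reactants: 13 (2S)-7-[(2-methylbut-3-en-2-yl)oxy]-2-{4-[(2-methylbut-3-en-2-yl)oxy]phenyl}-8-(3-methylbut-2-en-1-yl)-2,3-dihydro-4H-chromen-4-one
Product: 16 (2S)-7-hydroxy-2-[4-hydroxy-3-(3-methylbut-2-en-1-yl)phenyl]-6,8-bis(3-methylbut-2-en-1-yl)-2,3-dihydro-4H-chromen-4-one (target), via ring-A-rearranged monoether 14 (not isolated), via ring-B-rearranged monoether 15 (not isolated)
Conditions: degassed o-xylene, 125 °C, sealed tube, dark
Reagents that add atoms: none
Why: Double aromatic Claisen rearrangement: each 1,1-dimethylallyl ether shifts by [3,3] to its free ortho carbon (C6 on ring A, since C8 is occupied; C3' on ring B, where both ortho positions are equivalent) and enolises, in either order, to free the phenol and form the prenyl group. C2 is not involved and the medium is neutral and aprotic, so the (2S) configuration set in step 7 should be retained.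

## Compound list

1 | 2-methylbut-3-en-2-ol | C=CC(C)(C)O | starting material
2 | lithium 2-methylbut-3-en-2-olate | [Li+].[O-]C(C)(C)C=C | intermediate
3 | tert-butyl 2-methylbut-3-en-2-yl carbonate | C=CC(C)(C)OC(=O)OC(C)(C)C | intermediate
4 | 7-hydroxy-4H-chromen-4-one | O=c1ccoc2cc(O)ccc12 | starting material
5 | 7-[(2-methylbut-3-en-2-yl)oxy]-4H-chromen-4-one | C=CC(C)(C)Oc1ccc2c(c1)occc2=O | intermediate
6 | 7-hydroxy-8-(3-methylbut-2-en-1-yl)-4H-chromen-4-one | CC(C)=CCc1c(O)ccc2c1occc2=O | intermediate
7 | 7-[(2-methylbut-3-en-2-yl)oxy]-8-(3-methylbut-2-en-1-yl)-4H-chromen-4-one | CC(C)=CCc1c(OC(C)(C)C=C)ccc2c1occc2=O | intermediate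
8 | 4-bromophenol | Oc1ccc(Br)cc1 | starting material
9 | 1-bromo-4-[(2-methylbut-3-en-2-yl)oxy]benzene | C=CC(C)(C)Oc1ccc(Br)cc1 | intermediate
10 | {4-[(2-methylbut-3-en-2-yl)oxy]phenyl}lithium | [Li]c1ccc(OC(C)(C)C=C)cc1 | intermediate
11 | lithium {4-[(2-methylbut-3-en-2-yl)oxy]phenyl}triisopropoxyborate | [Li+].CC(C)O[B-](OC(C)C)(OC(C)C)c1ccc(OC(C)(C)C=C)cc1 | intermediate
12 | {4-[(2-methylbut-3-en-2-yl)oxy]phenyl}boronic acid | C=CC(C)(C)Oc1ccc(B(O)O)cc1 | intermediate
13 | (2S)-7-[(2-methylbut-3-en-2-yl)oxy]-2-{4-[(2-methylbut-3-en-2-yl)oxy]phenyl}-8-(3-methylbut-2-en-1-yl)-2,3-dihydro-4H-chromen-4-one | C=CC(C)(C)Oc1ccc([C@@H]2CC(=O)c3ccc(OC(C)(C)C=C)c(CC=C(C)C)c3O2)cc1 | intermediate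
14 | (2S)-7-hydroxy-2-{4-[(2-methylbut-3-en-2-yl)oxy]phenyl}-6,8-bis(3-methylbut-2-en-1-yl)-2,3-dihydro-4H-chromen-4-one | C=CC(C)(C)Oc1ccc([C@@H]2CC(=O)c3cc(CC=C(C)C)c(O)c(CC=C(C)C)c3O2)cc1 | intermediate
15 | (2S)-2-[4-hydroxy-3-(3-methylbut-2-en-1-yl)phenyl]-7-[(2-methylbut-3-en-2-yl)oxy]-8-(3-methylbut-2-en-1-yl)-2,3-dihydro-4H-chromen-4-one | CC(C)=CCc1cc([C@@H]2CC(=O)c3ccc(OC(C)(C)C=C)c(CC=C(C)C)c3O2)ccc1O | intermediate
16 | (2S)-7-hydroxy-2-[4-hydroxy-3-(3-methylbut-2-en-1-yl)phenyl]-6,8-bis(3-methylbut-2-en-1-yl)-2,3-dihydro-4H-chromen-4-one | CC(C)=CCc1cc([C@@H]2CC(=O)c3cc(CC=C(C)C)c(O)c(CC=C(C)C)c3O2)ccc1O | target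

## Step count and risks

Total step count: 8. Longest linear sequence: 6 (steps 1, 2, 3, 4, 7, 8); the ring-B branch (steps 5, 6) joins at step 7.

**Step 7 (key step).** Three things may go wrong:
- loss of chemoselectivity: aryl transfer from rhodium to a vinyl group followed by β-oxygen elimination, or ionisation of the tertiary allyl aryl ethers at the metal;
- slow addition to the electron-rich 7-alkoxychromone, so that protodeboronation of 12 takes over;
- erosion of the enantiomeric purity through opening of ring C.

The fallback avoids rhodium. It sets out from 7 and 3 and returns at 13.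
- Chromone 7 is opened with NaOH in aqueous EtOH at 70 °C (hydroxide adds at C2, retro-Claisen loss of formate) to 1-{2-hydroxy-4-[(2-methylbut-3-en-2-yl)oxy]-3-(3-methylbut-2-en-1-yl)phenyl}ethan-1-one F1.
- 4-Hydroxybenzaldehyde is etherified with 3 as in step 5 to 4-[(2-methylbut-3-en-2-yl)oxy]benzaldehyde F2.
- Claisen–Schmidt condensation (KOH, EtOH, rt) gives the 2'-hydroxychalcone F3, which is closed with NaOAc in EtOH to the racemic flavanone F4.
- Kinetic resolution by Noyori asymmetric transfer hydrogenation (RuCl[(R,R)-TsDPEN](p-cymene), HCO2Na, H2O/EtOAc) should reduce the (2R)-enantiomer to the cis-flavan-4-ol F5 and leave the (2S)-flavanone 13.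

**Step 8.** The tertiary ethers may fragment to phenol and isoprene, the ortho-prenylphenols may cyclise to chromans at the temperature needed, and ring C may open thermally with erosion of the enantiomeric purity.

The fallback moves both sigmatropic shifts in front of the stereocentre. It sets out from 7 and 9 and returns at 16.
- 7 is heated (PhNEt2, 130 °C) to 7-hydroxy-6,8-bis(3-methylbut-2-en-1-yl)-4H-chromen-4-one F6, which is protected (MOMCl, iPr2NEt) as the methoxymethyl ether F7.
- 9 is heated likewise to 4-bromo-2-(3-methylbut-2-en-1-yl)phenol F8, protected as the methoxymethyl ether F9, and converted by Miyaura borylation (B2pin2, PdCl2(dppf), KOAc, dioxane) into the pinacol boronate F10.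
- Rhodium-catalysed addition of F10 to F7 under the conditions of step 7 gives the bis(methoxymethyl) ether F11.
- Dilute HCl in MeOH at rt removes both acetals and gives 16.

**Step 3.** The shift may go to C6 instead of C8, or give both. The fallback carries the other regioisomer through. It sets out from 5 and returns at 16.
- 7-Hydroxy-6-(3-methylbut-2-en-1-yl)-4H-chromen-4-one F12 is etherified with 3 as in step 4 to the ether F13.
- F13 is coupled with 12 as in step 7 to the (2S)-flavanone F14.
- F14 is heated as in step 8. The ring-A shift now has only C8 open, so the product is again 16.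

**Step 2 (the same holds for steps 4 and 5).** Zerovalent palladium may re-ionise the product ether, whose phenoxide is a good leaving group, with equilibration to the linear O-prenyl ether or C-allylation. The fallback builds the ether without a π-allyl intermediate. It sets out from 4 and returns at 5.
- 4 is alkylated with 3-chloro-3-methylbut-1-yne (CuCl2 cat., DBU, MeCN, 0 °C) to 7-[(2-methylbut-3-yn-2-yl)oxy]-4H-chromen-4-one F15.
- F15 is semihydrogenated (H2, Pd/CaCO3 poisoned with Pb(OAc)2, quinoline, EtOAc) to 5.

## Further compounds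

F1 | step 7 | 1-{2-hydroxy-4-[(2-methylbut-3-en-2-yl)oxy]-3-(3-methylbut-2-en-1-yl)phenyl}ethan-1-one | CC(=O)c1ccc(OC(C)(C)C=C)c(CC=C(C)C)c1O
F2 | step 7 | 4-[(2-methylbut-3-en-2-yl)oxy]benzaldehyde | C=CC(C)(C)Oc1ccc(C=O)cc1
F3 | step 7 | (E)-1-{2-hydroxy-4-[(2-methylbut-3-en-2-yl)oxy]-3-(3-methylbut-2-en-1-yl)phenyl}-3-{4-[(2-methylbut-3-en-2-yl)oxy]phenyl}prop-2-en-1-one | C=CC(C)(C)Oc1ccc(/C=C/C(=O)c2ccc(OC(C)(C)C=C)c(CC=C(C)C)c2O)cc1
F4 | step 7 | racemic 7-[(2-methylbut-3-en-2-yl)oxy]-2-{4-[(2-methylbut-3-en-2-yl)oxy]phenyl}-8-(3-methylbut-2-en-1-yl)-2,3-dihydro-4H-chromen-4-one | C=CC(C)(C)Oc1ccc(C2CC(=O)c3ccc(OC(C)(C)C=C)c(CC=C(C)C)c3O2)cc1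
F5 | step 7 | (2R,4R)-7-[(2-methylbut-3-en-2-yl)oxy]-2-{4-[(2-methylbut-3-en-2-yl)oxy]phenyl}-8-(3-methylbut-2-en-1-yl)-3,4-dihydro-2H-chromen-4-ol | C=CC(C)(C)Oc1ccc([C@H]2C[C@@H](O)c3ccc(OC(C)(C)C=C)c(CC=C(C)C)c3O2)cc1
F6 | step 8 | 7-hydroxy-6,8-bis(3-methylbut-2-en-1-yl)-4H-chromen-4-one | CC(C)=CCc1cc2c(occc2=O)c(CC=C(C)C)c1O
F7 | step 8 | 7-(methoxymethoxy)-6,8-bis(3-methylbut-2-en-1-yl)-4H-chromen-4-one | CC(C)=CCc1cc2c(occc2=O)c(CC=C(C)C)c1OCOC
F8 | step 8 | 4-bromo-2-(3-methylbut-2-en-1-yl)phenol | CC(C)=CCc1cc(Br)ccc1O
F9 | step 8 | 4-bromo-1-(methoxymethoxy)-2-(3-methylbut-2-en-1-yl)benzene | CC(C)=CCc1cc(Br)ccc1OCOC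
F10 | step 8 | 2-[4-(methoxymethoxy)-3-(3-methylbut-2-en-1-yl)phenyl]-4,4,5,5-tetramethyl-1,3,2-dioxaborolane | CC(C)=CCc1cc(B2OC(C)(C)C(C)(C)O2)ccc1OCOC
F11 | step 8 | (2S)-7-(methoxymethoxy)-2-[4-(methoxymethoxy)-3-(3-methylbut-2-en-1-yl)phenyl]-6,8-bis(3-methylbut-2-en-1-yl)-2,3-dihydro-4H-chromen-4-one | CC(C)=CCc1cc([C@@H]2CC(=O)c3cc(CC=C(C)C)c(OCOC)c(CC=C(C)C)c3O2)ccc1OCOC
F12 | step 3 | 7-hydroxy-6-(3-methylbut-2-en-1-yl)-4H-chromen-4-one | CC(C)=CCc1cc2c(cc1O)occc2=O
F13 | step 3 | 7-[(2-methylbut-3-en-2-yl)oxy]-6-(3-methylbut-2-en-1-yl)-4H-chromen-4-one | CC(C)=CCc1cc2c(cc1OC(C)(C)C=C)occc2=O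
F14 | step 3 | (2S)-7-[(2-methylbut-3-en-2-yl)oxy]-2-{4-[(2-methylbut-3-en-2-yl)oxy]phenyl}-6-(3-methylbut-2-en-1-yl)-2,3-dihydro-4H-chromen-4-one | C=CC(C)(C)Oc1ccc([C@@H]2CC(=O)c3cc(CC=C(C)C)c(OC(C)(C)C=C)cc3O2)cc1
F15 | step 2 | 7-[(2-methylbut-3-yn-2-yl)oxy]-4H-chromen-4-one | C#CC(C)(C)Oc1ccc2c(c1)occc2=O
A1 | alternative 1 | 1-[2-hydroxy-4-(methoxymethoxy)-3,5-bis(3-methylbut-2-en-1-yl)phenyl]ethan-1-one | CC(=O)c1cc(CC=C(C)C)c(OCOC)c(CC=C(C)C)c1O
A2 | alternative 1 | 4-(methoxymethoxy)-3-(3-methylbut-2-en-1-yl)benzaldehyde | COCOc1ccc(C=O)cc1CC=C(C)C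
A3 | alternative 1 | (E)-1-[2,4-dihydroxy-3,5-bis(3-methylbut-2-en-1-yl)phenyl]-3-[4-hydroxy-3-(3-methylbut-2-en-1-yl)phenyl]prop-2-en-1-one | CC(C)=CCc1cc(/C=C/C(=O)c2cc(CC=C(C)C)c(O)c(CC=C(C)C)c2O)ccc1O
A4 | alternative 1 | racemic 7-hydroxy-2-[4-hydroxy-3-(3-methylbut-2-en-1-yl)phenyl]-6,8-bis(3-methylbut-2-en-1-yl)-2,3-dihydro-4H-chromen-4-one | CC(C)=CCc1cc(C2CC(=O)c3cc(CC=C(C)C)c(O)c(CC=C(C)C)c3O2)ccc1O
A5 | alternative 2 | 4-(methoxymethoxy)-3,5-bis(3-methylbut-2-en-1-yl)benzyne | COCOC1=C(CC=C(C)C)C#CC=C1CC=C(C)C
A6 | alternative 2 | (E)-3-[4-(methoxymethoxy)-3-(3-methylbut-2-en-1-yl)phenyl]prop-2-enoic acid | COCOc1ccc(/C=C/C(=O)O)cc1CC=C(C)C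
A7 | alternative 3 | (2S)-7-hydroxy-2-(4-hydroxyphenyl)-2,3-dihydro-4H-chromen-4-one | O=C1C[C@@H](c2ccc(O)cc2)Oc2cc(O)ccc12
A8 | alternative 3 | (2S)-7-hydroxy-2-(4-hydroxy-3-iodophenyl)-6,8-diiodo-2,3-dihydro-4H-chromen-4-one | O=C1C[C@@H](c2ccc(O)c(I)c2)Oc2c(I)c(O)c(I)cc12
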